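Conventions: eudesmane numbering is used throughout (ring A = C1–C5 and C10; ring B = C5–C10; C11, C12, C13 = α-carbon, carboxyl carbon and methylene carbon of the arm on C7). β is the face of the C10 methyl group, α the other face. TBS = tert-butyldimethylsilyl, TES = triethylsilyl, TMS = trimethylsilyl.

## The problem

Target 29 is a 15-nor-eudesmane: a trans-fused decalin whose ring A carries a secondary alcohol at C1 and a ketone at C4, and whose ring B carries three contiguous substituents (C6 hydroxyl, C7 methyl acrylate unit, C8 2-(hydroxymethyl)acrylate ester) next to the quaternary, methyl-bearing C10. In the chair–chair trans-decalin every substituent except the axial C10 methyl is equatorial. C5 and C7 can therefore be corrected by enolisation whenever a carbonyl sits next to them, and C1 can be set by axial hydride delivery away from the C10 methyl. C6 has no such handle and must come out of the ring-forming step, and C8 is the awkward centre, because the same methyl group blocks axial hydride delivery there. The absolute configuration has to be introduced at the quaternary carbon C10, from which the other five centres are relayed. The functionality is fragile: the C4 ketone and C6 hydroxyl form an aldol pair (dehydration, retro-aldol, C5 epimerisation under base), both acrylates are Michael acceptors, the C6 and C8 oxygens can lactonise onto C12, and C7–H lies between two oxygenated carbons and γ to the acrylate, so a C8 ketone and the C11 methylene must never coexist. The methylene therefore has to be made by ester enolate chemistry at a point where no ketone is present, and the acyl group and the free hydroxyls must appear last under non-basic conditions. The enabling feature is the oxygen pattern: ring A holds oxygen at C1 and C4, para to each other and flanking C10 (methyl) and C5 (hydrogen), which is a methyl-1,4-benzoquinone, and ring B holds oxygen at C6 and C8 with a carbon arm at C7, which is a 2-substituted 1,3-dioxygenated butadiene, so ring B is a Diels–Alder adduct across the C5=C10 bond of the quinone.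

## Retrosynthesis

Endgame (29 ⇒ 28 ⇒ 27 ⇒ 22 + 25). The three O–Si bonds of 28 are cut first, then the C4 ketone is traced to the carbinol 27, then the C8–O acyl bond is cut to give diol 22 and acid 25. The acyl group is cut ahead of anything in the ring system because a 2-(hydroxymethyl)acrylate survives neither enolate nor hydride chemistry. The C4 ketone is carried as a carbinol because the methylenation before it needs a strong base. 22 is much simpler: one ester, two free hydroxyls of very different accessibility (C8 equatorial, C4 axial under the C10 methyl). The forward steps must acylate C8 only, oxidise C4 and remove silicon without base.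

Methylene (22 ⇒ 21 ⇒ 19 ⇒ 17). The C11=C13 bond is cut by a Mannich–elimination sequence back to the saturated ester 17. This cut comes after the acyl cut and before any ketone is restored. Cutting it later would expose the acrylate ester at C8 to the amide base, and cutting it earlier would leave a C8 enol ether or ketone conjugated with the new alkene. The forward reaction needs a substrate whose only acidic C–H is at C11, which is why C4 and C8 are both TES-protected carbinols in 17.

Ring B oxidation level (17 ⇒ 16 ⇒ 15 ⇒ 14). The C8 carbinol is traced to ketone 15 and this to the enol silyl ether 14 that the cycloaddition delivers. A hydride would give the axial alcohol, so the forward reduction must be a single-electron one that ends at the equatorial carbinol. C7 is set when the enol ether is protonated. No C–C bond is cut here, but the precursor has two stereocentres fewer.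

Ring A oxidation level (14 ⇒ 13 ⇒ 12). The C1 and C4 carbinols are traced to diketone 12. Reducing both ketones and telling the alcohols apart by silylation is preferred to telling the ketones apart, because C4 must be reduced in any case and the two alcohols differ more (equatorial against 1,3-diaxial to the methyl). The forward reduction must deliver hydride axially at C1.

Methoxy group and ring fusion (12 ⇒ 10 ⇒ 9). The C2=C3 double bond and the C3 methoxy group are put back, and C5 is inverted, which leads to the cis-fused enedione 9. The methoxy group is kept this long because it controls the cycloaddition; it is then removed in the same reductive operation that saturates ring A. The forward steps ask for a base-mediated cis-to-trans equilibration without loss of the C6 silyloxy group, and a four-electron reduction.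

Key cut (9 ⇒ 6 + 8). The C9–C10 and C5–C6 bonds are cut together. Neighbouring cuts of ring B at C7–C8 or C6–C7 need a ring A fragment in which C1, C5 and C10 have already been set one by one. This cut instead divides the skeleton into two flat, achiral pieces, quinone 8 and diene 6, and forms the quaternary centre, C5 and C6 in one catalytic enantioselective step. The forward reaction must be selective for the methyl-bearing double bond, regioselective (C9 to C10), endo-selective and face-selective.

Building blocks (6 ⇒ 5 ⇒ 4 ⇒ 3 ⇒ 2 ⇒ 1; 8 ⇒ 7; 25 ⇒ 24 ⇒ 23). Diene 6 is the bis-silyl derivative of formyl ketone 4. The formyl carbon is attached at C3 of methyl levulinate 1 through its thermodynamic silyl enol ether 2 and the acetal 3, which fixes the regiochemistry that a direct formylation would leave open. Quinone 8 is the para-oxidation product of phenol 7. Acid 25 comes from commercial ester 23 by silylation and saponification.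

## Roads not taken

Alternative 1: The C5–C10 bond is cut, which opens both rings to the ten-membered 1,10-epoxygermacrene ester A2. In the forward direction Cp2TiCl (trivalent titanium) opens the epoxide at the tertiary carbon, the C10 radical adds across the ring to C5 of the C4=C5 alkene, and the C4 radical ends as the exocyclic C4 methylene of dienoate A1. The merits are real. One step makes the bicycle and sets C1, C5 and C10 from the chair–chair conformation of the macrocycle. The C6–C8 substituents and the finished acrylate are carried through, and the C4 methylene could later be cleaved by ozone in preference to the electron-poor acrylate. In ring-forming economy and in the endgame this road is better than the chosen one: it needs no C5 epimerisation, no redox parking of C4 and no strong-base methylenation after ring formation. Its weakness is A2 itself. A2 is a ten-membered ring with an E-trisubstituted alkene, a stereodefined epoxide and three contiguous stereocentres, and it must be assembled and closed before the key step can be tried. The outcome of the cyclisation also depends on the conformation of a macrocycle loaded with two bulky ethers, and the acrylate is a potential radical acceptor under the titanium conditions. The chosen plan sets against this two commercial-grade achiral components, a catalytic source of absolute configuration and three stereocentres in its first ring-forming step, and it pays with a longer sequence after the key step.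

Alternative 2: The C7–C8 bond is cut, which leads to the ring A aldehyde A4 carrying a trisubstituted C7=C11 alkene. In the forward direction Me2AlCl activates the C8 aldehyde for an intramolecular carbonyl-ene reaction that closes ring B and gives decalin A3 with a free C8 hydroxyl and a C7 isopropenyl group. The merit is that C7 and C8 are set together in the ring closure, trans-diequatorial from a chair transition state. This solves directly the centre that the chosen plan reaches only through enol ether cleavage and a thermodynamically steered reduction, and in that respect this road is better. The weak points lie elsewhere. A3 carries an isopropenyl group, so C12 must be raised from methyl to ester (allylic oxidation and two further oxidations) in a molecule full of silyl ethers. A4 needs C1, C5, C6 and C10 set beforehand on a monocycle, with C6 coming from an addition next to the future ring fusion. Chloride capture and Prins-type paths compete with the ene reaction. The chosen plan brings C12 at the ester level from the start and sets C5, C6 and C10 in one step, at the price of an uncertain C8 reduction.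

Alternative 3: The C6–C7 bond is cut, which leads to the aldehyde allylboronate A6. On heating, the γ-carbon C7 of the 2-(methoxycarbonyl)allylboronate adds to the C6 aldehyde through a cyclic boron–oxygen transition state and gives decalin A5 with the C6 hydroxyl, C7 and the C11=C13 methylene all formed at once. On the acrylate problem this road is clearly better than the chosen one: no enolate chemistry is needed, so the roughly six steps of protecting-group and redox traffic around the methylenation disappear, and A5 is only a ketal removal, an ether-to-ester exchange and a desilylation away from 29. Its weak points are three. 2-Alkoxycarbonyl allylboronates are deactivated and need forcing, and the borate of the product tends to close onto C12 to the α-methylene lactone, expelling the methyl ester that the target needs. A6 requires C1, C5, C8 and C10 to be set one by one and a stereodefined trisubstituted alkene with allylic boron, with C5 epimerisable next to the aldehyde. The C6/C7 relationship depends on alkene geometry inside a constrained bicyclic transition state. The chosen plan sets against this a front end of five simple steps and a catalytic enantioselective key step; its disadvantage is the endgame.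

Key step: step 6

Assumption: (S)-BINOL is taken as the ligand enantiomer that gives 9 as drawn; the sense of induction has to be confirmed on 9, and if it is the opposite, (R)-BINOL is used with no other change.
Remark: the C4 carbinol of 13–27 is drawn as the expected 4β epimer; this centre is temporary and is removed in step 20.

Step 1
Reactants: 1 methyl levulinate (methyl 4-oxopentanoate)
Product: 2 methyl (Z)-4-(trimethylsilyloxy)pent-3-enoate
Conditions: TMSCl, NaI, Et3N, MeCN, rt
Reagents that add atoms: chlorotrimethylsilane, C[Si](C)(C)Cl
Why: Soft enolisation by Me3SiI formed in the flask, under equilibrating conditions, gives mainly the more substituted (thermodynamic) silyl enol ether of a methyl ketone, here the C3=C4 isomer; the minor terminal isomer does not lead to 3 and is removed by distillation or after step 2.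

Step 2
Reactants: 2 methyl (Z)-4-(trimethylsilyloxy)pent-3-enoate
Product: 3 methyl 3-(dimethoxymethyl)-4-oxopentanoate (racemic)
Conditions: HC(OMe)3, TMSOTf (10 mol %), CH2Cl2, −78 °C
Reagents that add atoms: trimethyl orthoformate, COC(OC)OC
Why: Mukaiyama-type addition of a silyl enol ether to the dimethoxycarbenium ion released from the orthoformate; the new C–C bond can only form at the enol ether carbon C3, so the masked formyl group is placed between the ketone and the ester arm. The stereocentre at C3 is without consequence because this carbon becomes sp2 in step 4.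

Step 3
Reactants: 3 methyl 3-(dimethoxymethyl)-4-oxopentanoate
Product: 4 methyl 3-formyl-4-oxopentanoate (present mainly as its hydroxymethylene enol)
Conditions: 1 M HCl, THF, 0 °C → rt
Reagents that add atoms: water, O
Why: Acid hydrolysis of the dimethyl acetal; the β-keto aldehyde is stabilised as its hydrogen-bonded enol and is used without storage.

Step 4
Reactants: 4 methyl 3-formyl-4-oxopentanoate
Product: 6 methyl (E)-3-[(tert-butyldimethylsilyloxy)methylene]-4-(tert-butyldimethylsilyloxy)pent-4-enoate (diene), via mono-silylated enone 5 (not isolated)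
Conditions: TBSOTf (2.2 equiv), Et3N, Et2O, 0 °C → rt
Reagents that add atoms: tert-butyldimethylsilyl trifluoromethanesulfonate, CC(C)(C)[Si](C)(C)OS(=O)(=O)C(F)(F)F
Why: O-Silylation of the enol gives 5, and soft enolisation of its O-silylated ketone can only remove a methyl hydrogen, which gives the cross-conjugated 2-silyloxydiene (the standard route to 1-oxy-3-silyloxybutadienes). The E geometry (silyloxy group trans to the bulky 2-silyloxyvinyl group) should prevail through reversible rotation in the oxocarbenium intermediate; any Z isomer cannot reach the s-cis conformation and would be a spectator in step 6.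

Step 5
Reactants: 7 2-methoxy-5-methylphenol
Product: 8 2-methoxy-5-methyl-1,4-benzoquinone
Conditions: (KSO3)2NO (2.2 equiv), KH2PO4, H2O/acetone, rt
Reagents that add atoms: potassium nitrosodisulfonate (KSO3)2NO, [K+].[K+].[O-]S(=O)(=O)N([O])S(=O)(=O)[O-]
Why: Teuber oxidation: a phenol with a free para position is oxidised by two equivalents of the nitroxide to the para-quinone, the new oxygen entering para to the hydroxyl.

Step 6
Reactants: 6 methyl (E)-3-[(tert-butyldimethylsilyloxy)methylene]-4-(tert-butyldimethylsilyloxy)pent-4-enoate; 8 2-methoxy-5-methyl-1,4-benzoquinone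
Product: 9 methyl (5β,6α)-6,8-bis(tert-butyldimethylsilyloxy)-3-methoxy-1,4-dioxo-13,15-dinoreudesma-2,7-dien-12-oate (cis-fused adduct)
Conditions: (S)-BINOL–TiCl2 (20 mol %; from (S)-BINOL and TiCl2(OiPr)2, 4 Å MS), toluene, −78 → −30 °C
Reagents that add atoms: none
Why: Concerted but asynchronous [4+2] cycloaddition (catalytic enantioselective quinone Diels–Alder reaction with a 1,3-dioxygenated diene): the titanium centre (tetravalent) is chelated by the C4 carbonyl oxygen and the neighbouring C3 methoxy oxygen of 8, which makes C10, the β-carbon of that activated carbonyl, the most electrophilic site. The CH2 terminus C9 of 6, the carbon with the largest HOMO coefficient of such a diene, bonds to C10 ahead of C6–C5 bond formation, so the quaternary methyl carbon ends next to C9 and the silyloxy carbon next to C5. Ring B closes as a six-membered ring by suprafacial–suprafacial addition of the two components. C10 and C5 come out cis because both new bonds form on one face of the quinone double bond; C6 is fixed relative to them by the E geometry of the silyloxyvinyl terminus together with the endo transition state, which places the C6 oxygen on the face opposite the C5 hydrogen; the absolute sense is set by the BINOL ligand, which screens one face of the chelated quinone. Three selectivities are needed: site selectivity for the methyl-bearing double bond (the other one is a vinylogous ester, deactivated by the methoxy group), regioselectivity (chelation and diene polarisation act in the same direction) and endo selectivity (secondary overlap with the enedione, reinforced by the Lewis acid). The angular methyl group blocks aromatisation of the adduct, and TBS groups are used because they resist Lewis-acid desilylation and Mukaiyama–Michael side paths better than TMS groups.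

Step 7
Reactants: 9 cis-fused adduct
Product: 10 methyl (5α,6α)-6,8-bis(tert-butyldimethylsilyloxy)-3-methoxy-1,4-dioxo-13,15-dinoreudesma-2,7-dien-12-oate (trans-fused)
Conditions: DBU (0.2 equiv), CH2Cl2, 0 °C
Reagents that add atoms: none
Why: Base-mediated epimerisation through the C4 dienolate (C5–H is vinylogously acidic across the enedione); angular-methyl methoxy-enedione adducts of this kind are more stable trans-fused, so equilibration should set the 5α hydrogen. A catalytic amidine at 0 °C is chosen because the pseudo-equatorial C6 silyloxy group is poorly aligned with the dienolate and should not be expelled under such mild conditions.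

Step 8
Reactants: 10 trans-fused methoxy-enedione
Product: 12 methyl (5α,6α)-6,8-bis(tert-butyldimethylsilyloxy)-1,4-dioxo-13,15-dinoreudesm-7-en-12-oate, via 3-methoxy diketone 11 (not isolated)
Conditions: SmI2 (4.5 equiv), THF/MeOH, −78 °C
Reagents that add atoms: none
Why: Samarium diiodide first reduces the enedione double bond and then cleaves the C3 methoxy group, which is now α to the C4 ketone (reduction of α-heteroatom-substituted ketones); four electrons in all give the saturated 1,4-diketone. The samarium enolate formed in the cleavage lies towards C3, so C5 is not touched, and ester, enol silyl ether and silyl ether are inert at −78 °C without a stronger activator.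

Step 9
Reactants: 12 trans-fused 1,4-diketone
Product: 13 methyl (1β,4β,5α,6α)-6,8-bis(tert-butyldimethylsilyloxy)-1,4-dihydroxy-13,15-dinoreudesm-7-en-12-oate
Conditions: NaBH4, MeOH/CH2Cl2, −20 °C → rt
Reagents that add atoms: none
Why: Borohydride reduction of both ring A ketones: at C1 the hydride enters axially from the α face, away from the axial C10 methyl group, and gives the equatorial 1β alcohol (sets C1); at C4 the axial β trajectory is blocked by the same methyl group, so the axial 4β alcohol is expected. The C4 carbinol is only a parked form of the ketone, so its configuration does not matter; the ester and the enol silyl ether survive borohydride in methanol.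

Step 10
Reactants: 13 1β,4β-diol
Product: 14 methyl (1β,4β,5α,6α)-1,6,8-tris(tert-butyldimethylsilyloxy)-4-hydroxy-13,15-dinoreudesm-7-en-12-oate
Conditions: TBSCl, imidazole, DMF, rt
Reagents that add atoms: tert-butyldimethylsilyl chloride, CC(C)(C)[Si](C)(C)Cl
Why: Silyl ether formation at the equatorial C1 hydroxyl; the C4 hydroxyl is axial, 1,3-diaxial to the C10 methyl group and flanked by the ring fusion and the C6 silyl ether, and should not react with the bulky chlorosilane.

Step 11
Reactants: 14 C1 silyl ether with ring B enol silyl ether
Product: 15 methyl (1β,4β,5α,6α,7α-H)-1,6-bis(tert-butyldimethylsilyloxy)-4-hydroxy-8-oxo-13,15-dinoreudesman-12-oate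
Conditions: Bu4NF, AcOH, THF, −20 °C
Reagents that add atoms: none
Why: Fluoride attacks the enol silyl ether much faster than the secondary alkyl silyl ethers, and acetic acid protonates the enolate at once so that no free base is left to eliminate the β-silyloxy group at C6. Protonation at C7 is axial, from the α face, and gives the equatorial CH2CO2Me arm, which is also the thermodynamic arrangement (sets C7).

Step 12
Reactants: 15 C8 ketone
Product: 16 methyl (1β,4β,5α,6α,7α-H,8α)-1,6-bis(tert-butyldimethylsilyloxy)-4,8-dihydroxy-13,15-dinoreudesman-12-oate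
Conditions: SmI2 (2.5 equiv), H2O, Et3N, THF, 0 °C
Reagents that add atoms: none
Why: Single-electron reduction of the ketone by SmI2 activated by water and amine; the intermediate places the bulky oxygen–samarium group equatorial and is protonated on carbon from the axial side, giving the equatorial (thermodynamic) 8α alcohol (sets C8), whereas hydride reagents would be driven to the axial alcohol because the C10 methyl blocks their axial approach. Two electrons per ketone and a short reaction time leave the methyl ester and the silyl ethers untouched.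

Step 13
Reactants: 16 4β,8α-diol
Product: 17 methyl (1β,4β,5α,6α,7α-H,8α)-1,6-bis(tert-butyldimethylsilyloxy)-4,8-bis(triethylsilyloxy)-13,15-dinoreudesman-12-oate
Conditions: TESOTf, 2,6-lutidine, CH2Cl2, −78 → 0 °C
Reagents that add atoms: triethylsilyl trifluoromethanesulfonate, CC[Si](CC)(CC)OS(=O)(=O)C(F)(F)F
Why: Silyl ether formation with the triflate, which is reactive enough to cover the hindered C4 hydroxyl as well; both carbinols are thereby masked for the enolate chemistry that follows.

Step 14
Reactants: 17 fully silylated ester
Product: 19 methyl (1β,4β,5α,6α,7α-H,8α)-1,6-bis(tert-butyldimethylsilyloxy)-13-(dimethylamino)-4,8-bis(triethylsilyloxy)-15-noreudesman-12-oate (C11 epimers), via lithium ester enolate 18 (not isolated)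
Conditions: LiN(iPr)2, THF, −78 °C; then CH2=NMe2+ I−, −78 → 0 °C
Reagents that add atoms: N,N-dimethylmethyleneiminium iodide (Eschenmoser's salt), C=[N+](C)C.[I-]
Why: With every other carbonyl group masked, the amide base can only deprotonate C11, and the lithium ester enolate 18 is aminomethylated by the iminium salt (Mannich reaction). The C11 stereocentre is formed as a mixture and is removed in step 15.

Step 15
Reactants: 19 β-dimethylamino ester
Product: 21 methyl (1β,4β,5α,6α,7α-H,8α)-1,6-bis(tert-butyldimethylsilyloxy)-4,8-bis(triethylsilyloxy)-15-noreudesm-11(13)-en-12-oate, via trimethylammonium iodide 20 (not isolated)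
Conditions: MeI, MeOH, rt; then aq. NaHCO3, EtOAc, rt
Reagents that add atoms: none
Why: N-Methylation to the quaternary ammonium salt 20 and base-induced β-elimination of trimethylamine give the acrylate (second half of the Mannich–elimination methylenation of esters); hydrogencarbonate is too weak to deprotonate C7, so the double bond stays exocyclic.

Step 16
Reactants: 21 bis-TES acrylate
Product: 22 methyl (1β,4β,5α,6α,7α-H,8α)-1,6-bis(tert-butyldimethylsilyloxy)-4,8-dihydroxy-15-noreudesm-11(13)-en-12-oate
Conditions: PPTS, MeOH/CH2Cl2, 0 °C → rt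
Reagents that add atoms: none
Why: Acid-catalysed methanolysis removes triethylsilyl ethers far faster than secondary TBS ethers, so both temporary groups leave while C1 and C6 stay protected; methanol as solvent also disfavours lactonisation onto the methyl ester.

Step 17
Reactants: 23 methyl 2-(hydroxymethyl)acrylate
Product: 24 methyl 2-[(tert-butyldimethylsilyloxy)methyl]acrylate
Conditions: TBSCl, imidazole, CH2Cl2, 0 °C → rt
Reagents that add atoms: tert-butyldimethylsilyl chloride, CC(C)(C)[Si](C)(C)Cl
Why: Standard silylation of a primary allylic alcohol.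

Step 18
Reactants: 24 methyl 2-[(tert-butyldimethylsilyloxy)methyl]acrylate
Product: 25 2-[(tert-butyldimethylsilyloxy)methyl]acrylic acid
Conditions: LiOH (1.1 equiv), THF/H2O, 0 °C; then 1 M HCl to pH 4
Reagents that add atoms: lithium hydroxide, [Li+].[OH-]
Why: Saponification of the methyl ester; low temperature and a small excess of hydroxide limit conjugate addition, and acidification only to pH 4 keeps the primary silyl ether.

Step 19
Reactants: 22 4β,8α-diol acrylate; 25 2-[(tert-butyldimethylsilyloxy)methyl]acrylic acid
Product: 27 methyl (1β,4β,5α,6α,7α-H,8α)-1,6-bis(tert-butyldimethylsilyloxy)-8-{2-[(tert-butyldimethylsilyloxy)methyl]acryloyloxy}-4-hydroxy-15-noreudesm-11(13)-en-12-oate, via Yamaguchi mixed anhydride 26 (not isolated)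
Conditions: 25, 2,4,6-Cl3C6H2COCl, Et3N, THF, rt; then 22, DMAP, toluene, 0 °C → rt
Reagents that add atoms: none
Why: Yamaguchi esterification through mixed anhydride 26: the equatorial C8 hydroxyl is acylated, while the C4 hydroxyl, axial and 1,3-diaxial to the C10 methyl group, should not compete at 0 °C with about one equivalent of the anhydride. The configuration at C8 is retained because the C8–O bond is not broken.

Step 20
Reactants: 27 C8 ester with free C4 hydroxyl
Product: 28 methyl (1β,5α,6α,7α-H,8α)-1,6-bis(tert-butyldimethylsilyloxy)-8-{2-[(tert-butyldimethylsilyloxy)methyl]acryloyloxy}-4-oxo-15-noreudesm-11(13)-en-12-oate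
Conditions: Dess–Martin periodinane, CH2Cl2, 0 °C → rt
Reagents that add atoms: none
Why: Dess–Martin oxidation of the one remaining free alcohol returns the C4 ketone under neutral conditions, so the 5α hydrogen, the β-silyloxy ketone and both acrylates are not disturbed.

Step 21
Reactants: 28 tris-silylated ketone
Product: 29 methyl (1β,5α,6α,7α-H,8α)-1,6-dihydroxy-8-{[2-(hydroxymethyl)acryloyl]oxy}-4-oxo-15-noreudesm-11(13)-en-12-oate (CNP0144895.1; 1R,5S,6S,7S,8S,10R in eudesmane numbering)
Conditions: HF·pyridine, pyridine/THF, 0 °C → rt
Reagents that add atoms: none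
Why: Acidic fluoride removes all three TBS ethers without generating alkoxide or enolate, which avoids retro-aldol or elimination at C4–C6, acyl migration from O8 and conjugate additions; the diequatorial 1,3-relationship of O6 and O8 also disfavours acyl transfer.

## Compound list

1 | methyl levulinate (methyl 4-oxopentanoate) | CC(=O)CCC(=O)OC | starting material
2 | methyl (Z)-4-(trimethylsilyloxy)pent-3-enoate | C/C(O[Si](C)(C)C)=C/CC(=O)OC | intermediate
3 | methyl 3-(dimethoxymethyl)-4-oxopentanoate (racemic) | COC(OC)C(CC(=O)OC)C(C)=O | intermediate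
4 | methyl 3-formyl-4-oxopentanoate (mainly as hydroxymethylene enol) | CC(=O)C(C=O)CC(=O)OC | intermediate
5 | methyl (E)-3-[(tert-butyldimethylsilyloxy)methylene]-4-oxopentanoate (not isolated) | CC(=O)/C(CC(=O)OC)=C/O[Si](C)(C)C(C)(C)C | intermediate
6 | methyl (E)-3-[(tert-butyldimethylsilyloxy)methylene]-4-(tert-butyldimethylsilyloxy)pent-4-enoate | CC(C)(C)[Si](C)(C)O/C=C(/C(=C)O[Si](C)(C)C(C)(C)C)CC(=O)OC | intermediate
7 | 2-methoxy-5-methylphenol | COc1ccc(C)cc1O | starting material
8 | 2-methoxy-5-methyl-1,4-benzoquinone | COC1=CC(=O)C(C)=CC1=O | intermediate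
9 | cis-fused adduct: methyl (5β,6α)-6,8-bis(TBS-oxy)-3-methoxy-1,4-dioxo-13,15-dinoreudesma-2,7-dien-12-oate | CC(C)(C)[Si](C)(C)OC=1C[C@@]2(C)C(=O)C=C(OC)C(=O)[C@H]2[C@@H](O[Si](C)(C)C(C)(C)C)C=1CC(=O)OC | intermediate
10 | trans-fused enedione: methyl (5α,6α)-6,8-bis(TBS-oxy)-3-methoxy-1,4-dioxo-13,15-dinoreudesma-2,7-dien-12-oate | CC(C)(C)[Si](C)(C)OC=1C[C@@]2(C)C(=O)C=C(OC)C(=O)[C@@H]2[C@@H](O[Si](C)(C)C(C)(C)C)C=1CC(=O)OC | intermediate
11 | methyl (5α,6α)-6,8-bis(TBS-oxy)-3-methoxy-1,4-dioxo-13,15-dinoreudesm-7-en-12-oate (C3 epimers; not isolated) | CC(C)(C)[Si](C)(C)OC=1C[C@@]2(C)C(=O)CC(OC)C(=O)[C@@H]2[C@@H](O[Si](C)(C)C(C)(C)C)C=1CC(=O)OC | intermediate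
12 | methyl (5α,6α)-6,8-bis(TBS-oxy)-1,4-dioxo-13,15-dinoreudesm-7-en-12-oate | CC(C)(C)[Si](C)(C)OC=1C[C@@]2(C)C(=O)CCC(=O)[C@@H]2[C@@H](O[Si](C)(C)C(C)(C)C)C=1CC(=O)OC | intermediate
13 | methyl (1β,4β,5α,6α)-6,8-bis(TBS-oxy)-1,4-dihydroxy-13,15-dinoreudesm-7-en-12-oate | CC(C)(C)[Si](C)(C)OC=1C[C@@]2(C)[C@H](O)CC[C@H](O)[C@@H]2[C@@H](O[Si](C)(C)C(C)(C)C)C=1CC(=O)OC | intermediate
14 | methyl (1β,4β,5α,6α)-1,6,8-tris(TBS-oxy)-4-hydroxy-13,15-dinoreudesm-7-en-12-oate | CC(C)(C)[Si](C)(C)OC=1C[C@@]2(C)[C@H](O[Si](C)(C)C(C)(C)C)CC[C@H](O)[C@@H]2[C@@H](O[Si](C)(C)C(C)(C)C)C=1CC(=O)OC | intermediate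
15 | methyl (1β,4β,5α,6α,7α-H)-1,6-bis(TBS-oxy)-4-hydroxy-8-oxo-13,15-dinoreudesman-12-oate | O=C1C[C@@]2(C)[C@H](O[Si](C)(C)C(C)(C)C)CC[C@H](O)[C@@H]2[C@@H](O[Si](C)(C)C(C)(C)C)[C@@H]1CC(=O)OC | intermediate
16 | methyl (1β,4β,5α,6α,7α-H,8α)-1,6-bis(TBS-oxy)-4,8-dihydroxy-13,15-dinoreudesman-12-oate | O[C@H]1C[C@@]2(C)[C@H](O[Si](C)(C)C(C)(C)C)CC[C@H](O)[C@@H]2[C@@H](O[Si](C)(C)C(C)(C)C)[C@@H]1CC(=O)OC | intermediate
17 | methyl (1β,4β,5α,6α,7α-H,8α)-1,6-bis(TBS-oxy)-4,8-bis(TES-oxy)-13,15-dinoreudesman-12-oate | CC[Si](CC)(CC)O[C@H]1C[C@@]2(C)[C@H](O[Si](C)(C)C(C)(C)C)CC[C@H](O[Si](CC)(CC)CC)[C@@H]2[C@@H](O[Si](C)(C)C(C)(C)C)[C@@H]1CC(=O)OC | intermediate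
18 | lithium enolate of ester 17 (not isolated) | [Li+].CC[Si](CC)(CC)O[C@H]1C[C@@]2(C)[C@H](O[Si](C)(C)C(C)(C)C)CC[C@H](O[Si](CC)(CC)CC)[C@@H]2[C@@H](O[Si](C)(C)C(C)(C)C)[C@@H]1C=C([O-])OC | intermediate
19 | methyl (1β,4β,5α,6α,7α-H,8α)-1,6-bis(TBS-oxy)-13-(dimethylamino)-4,8-bis(TES-oxy)-15-noreudesman-12-oate (C11 epimers) | CC[Si](CC)(CC)O[C@H]1C[C@@]2(C)[C@H](O[Si](C)(C)C(C)(C)C)CC[C@H](O[Si](CC)(CC)CC)[C@@H]2[C@@H](O[Si](C)(C)C(C)(C)C)[C@@H]1C(CN(C)C)C(=O)OC | intermediate
20 | 13-trimethylammonium iodide of 19 (not isolated) | [I-].CC[Si](CC)(CC)O[C@H]1C[C@@]2(C)[C@H](O[Si](C)(C)C(C)(C)C)CC[C@H](O[Si](CC)(CC)CC)[C@@H]2[C@@H](O[Si](C)(C)C(C)(C)C)[C@@H]1C(C[N+](C)(C)C)C(=O)OC | intermediate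
21 | methyl (1β,4β,5α,6α,7α-H,8α)-1,6-bis(TBS-oxy)-4,8-bis(TES-oxy)-15-noreudesm-11(13)-en-12-oate | CC[Si](CC)(CC)O[C@H]1C[C@@]2(C)[C@H](O[Si](C)(C)C(C)(C)C)CC[C@H](O[Si](CC)(CC)CC)[C@@H]2[C@@H](O[Si](C)(C)C(C)(C)C)[C@@H]1C(=C)C(=O)OC | intermediate
22 | methyl (1β,4β,5α,6α,7α-H,8α)-1,6-bis(TBS-oxy)-4,8-dihydroxy-15-noreudesm-11(13)-en-12-oate | O[C@H]1C[C@@]2(C)[C@H](O[Si](C)(C)C(C)(C)C)CC[C@H](O)[C@@H]2[C@@H](O[Si](C)(C)C(C)(C)C)[C@@H]1C(=C)C(=O)OC | intermediate
23 | methyl 2-(hydroxymethyl)acrylate | C=C(CO)C(=O)OC | starting material
24 | methyl 2-[(tert-butyldimethylsilyloxy)methyl]acrylate | C=C(CO[Si](C)(C)C(C)(C)C)C(=O)OC | intermediate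
25 | 2-[(tert-butyldimethylsilyloxy)methyl]acrylic acid | C=C(CO[Si](C)(C)C(C)(C)C)C(=O)O | intermediate
26 | 2-[(tert-butyldimethylsilyloxy)methyl]acrylic 2,4,6-trichlorobenzoic anhydride (not isolated) | C=C(CO[Si](C)(C)C(C)(C)C)C(=O)OC(=O)c1c(Cl)cc(Cl)cc1Cl | intermediate
27 | methyl (1β,4β,5α,6α,7α-H,8α)-1,6-bis(TBS-oxy)-8-{2-[(TBS-oxy)methyl]acryloyloxy}-4-hydroxy-15-noreudesm-11(13)-en-12-oate | C=C(CO[Si](C)(C)C(C)(C)C)C(=O)O[C@H]1C[C@@]2(C)[C@H](O[Si](C)(C)C(C)(C)C)CC[C@H](O)[C@@H]2[C@@H](O[Si](C)(C)C(C)(C)C)[C@@H]1C(=C)C(=O)OC | intermediate
28 | methyl (1β,5α,6α,7α-H,8α)-1,6-bis(TBS-oxy)-8-{2-[(TBS-oxy)methyl]acryloyloxy}-4-oxo-15-noreudesm-11(13)-en-12-oate | C=C(CO[Si](C)(C)C(C)(C)C)C(=O)O[C@H]1C[C@@]2(C)[C@H](O[Si](C)(C)C(C)(C)C)CCC(=O)[C@@H]2[C@@H](O[Si](C)(C)C(C)(C)C)[C@@H]1C(=C)C(=O)OC | intermediate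
29 | methyl (1β,5α,6α,7α-H,8α)-1,6-dihydroxy-8-{[2-(hydroxymethyl)acryloyl]oxy}-4-oxo-15-noreudesm-11(13)-en-12-oate (CNP0144895.1) | C=C(CO)C(=O)O[C@H]1C[C@@]2(C)[C@H](O)CCC(=O)[C@@H]2[C@@H](O)[C@@H]1C(=C)C(=O)OC | target

## Step count and least certain steps

Total: 21 steps. Longest linear sequence: 18 steps (steps 1–4, 6–16 and 19–21, from methyl levulinate 1).

Step 6 (key step). The most likely failures are insufficient face or endo selectivity, and consumption of the diene by Lewis-acid desilylation or by Mukaiyama–Michael addition without ring closure. The quaternary centre forms slowly, which gives these paths time. The fallback gives up asymmetric induction. Diene 6 and quinone 8 are heated in toluene without a ligand; the electronic bias of the methoxyquinone already directs C9 to C10. This gives 9 together with its mirror-image adduct F1. The racemate is resolved by preparative chromatography on a chiral stationary phase and the route resumes at 9.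

Step 7. The dienolate may expel the C6 silyloxy group (E1cB elimination), or the equilibrium may not favour the trans isomer while ring A is still an enedione and the C6 substituent lies next to the C4 carbonyl. The fallback reverses the order of steps 7 and 8. Adduct 9 is reduced with SmI2 in THF/MeOH exactly as in step 8 to the cis-fused saturated diketone F2. In F2 the C5 hydrogen is an ordinary ketone α-hydrogen and the leaving group is no longer vinylogously activated. F2 is equilibrated with DBU in toluene and rejoins the route at 12.

Step 10. Site selectivity may be lost, with silylation at the C4 hydroxyl as well as or instead of C1, especially if step 9 delivers some of the equatorial C4 epimer. The fallback differentiates at the ketone level. Diketone 12 is treated with one equivalent of NaBH4 at −78 °C, where only C1 is open to axial attack (C4 is screened by the C10 methyl on one face and the C6 silyl ether on the other). This gives the 1β-hydroxy-4-ketone F3. F3 is silylated with TBSOTf and 2,6-lutidine to the C1 silyl ether 4-ketone F4. F4 is reduced at C4 with NaBH4 at room temperature and rejoins at 14.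

Step 12. Facial selectivity may be poor (protonation from the open face would give the axial 8β carbinol), the new alkoxide may lactonise onto C12, or the ester may be partly reduced. The fallback replaces thermodynamic reduction by hydride delivery and inversion. Ketone 15 is silylated with TESOTf to the C4 triethylsilyl ether ketone F5. F5 is reduced with LiBH(s-Bu)3 at −78 °C, which attacks equatorially and gives the axial 8β alcohol F6. A Mitsunobu reaction with 4-nitrobenzoic acid, PPh3 and diisopropyl azodicarboxylate inverts C8 to the 8α 4-nitrobenzoate F7. Methanolysis with K2CO3 in MeOH gives the 8α alcohol F8. Silylation with TESOTf returns to the route at 17.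

Step 19. Acylation may also occur at the C4 hydroxyl, or the flanked C8 hydroxyl may react so slowly that DMAP adds to the acrylate units instead. The fallback unmasks the two carbinols one after the other. Bis-TES ether 21 is treated briefly with PPTS in MeOH at −10 °C, which removes only the exposed C8 group and gives the C8 alcohol C4 triethylsilyl ether F9. F9 is esterified with 25 under the conditions of step 19 to the C8 ester C4 triethylsilyl ether F10. Removal of the remaining TES group with PPTS in MeOH at 0 °C rejoins the route at 27.

## Further compounds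

F1 | step 6 | mirror image of adduct 9 | CC(C)(C)[Si](C)(C)OC=1C[C@]2(C)C(=O)C=C(OC)C(=O)[C@@H]2[C@H](O[Si](C)(C)C(C)(C)C)C=1CC(=O)OC
F2 | step 7 | cis-fused diketone: methyl (5β,6α)-6,8-bis(TBS-oxy)-1,4-dioxo-13,15-dinoreudesm-7-en-12-oate | CC(C)(C)[Si](C)(C)OC=1C[C@@]2(C)C(=O)CCC(=O)[C@H]2[C@@H](O[Si](C)(C)C(C)(C)C)C=1CC(=O)OC
F3 | step 10 | methyl (1β,5α,6α)-6,8-bis(TBS-oxy)-1-hydroxy-4-oxo-13,15-dinoreudesm-7-en-12-oate | CC(C)(C)[Si](C)(C)OC=1C[C@@]2(C)[C@H](O)CCC(=O)[C@@H]2[C@@H](O[Si](C)(C)C(C)(C)C)C=1CC(=O)OC
F4 | step 10 | methyl (1β,5α,6α)-1,6,8-tris(TBS-oxy)-4-oxo-13,15-dinoreudesm-7-en-12-oate | CC(C)(C)[Si](C)(C)OC=1C[C@@]2(C)[C@H](O[Si](C)(C)C(C)(C)C)CCC(=O)[C@@H]2[C@@H](O[Si](C)(C)C(C)(C)C)C=1CC(=O)OC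
F5 | step 12 | methyl (1β,4β,5α,6α,7α-H)-1,6-bis(TBS-oxy)-4-(TES-oxy)-8-oxo-13,15-dinoreudesman-12-oate | O=C1C[C@@]2(C)[C@H](O[Si](C)(C)C(C)(C)C)CC[C@H](O[Si](CC)(CC)CC)[C@@H]2[C@@H](O[Si](C)(C)C(C)(C)C)[C@@H]1CC(=O)OC
F6 | step 12 | methyl (1β,4β,5α,6α,7α-H,8β)-1,6-bis(TBS-oxy)-4-(TES-oxy)-8-hydroxy-13,15-dinoreudesman-12-oate | O[C@@H]1C[C@@]2(C)[C@H](O[Si](C)(C)C(C)(C)C)CC[C@H](O[Si](CC)(CC)CC)[C@@H]2[C@@H](O[Si](C)(C)C(C)(C)C)[C@@H]1CC(=O)OC
F7 | step 12 | methyl (1β,4β,5α,6α,7α-H,8α)-1,6-bis(TBS-oxy)-4-(TES-oxy)-8-(4-nitrobenzoyloxy)-13,15-dinoreudesman-12-oate | [O-][N+](=O)c1ccc(cc1)C(=O)O[C@H]2C[C@@]3(C)[C@H](O[Si](C)(C)C(C)(C)C)CC[C@H](O[Si](CC)(CC)CC)[C@@H]3[C@@H](O[Si](C)(C)C(C)(C)C)[C@@H]2CC(=O)OC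
F8 | step 12 | methyl (1β,4β,5α,6α,7α-H,8α)-1,6-bis(TBS-oxy)-4-(TES-oxy)-8-hydroxy-13,15-dinoreudesman-12-oate | O[C@H]1C[C@@]2(C)[C@H](O[Si](C)(C)C(C)(C)C)CC[C@H](O[Si](CC)(CC)CC)[C@@H]2[C@@H](O[Si](C)(C)C(C)(C)C)[C@@H]1CC(=O)OC
F9 | step 19 | methyl (1β,4β,5α,6α,7α-H,8α)-1,6-bis(TBS-oxy)-4-(TES-oxy)-8-hydroxy-15-noreudesm-11(13)-en-12-oate | O[C@H]1C[C@@]2(C)[C@H](O[Si](C)(C)C(C)(C)C)CC[C@H](O[Si](CC)(CC)CC)[C@@H]2[C@@H](O[Si](C)(C)C(C)(C)C)[C@@H]1C(=C)C(=O)OC
F10 | step 19 | methyl (1β,4β,5α,6α,7α-H,8α)-1,6-bis(TBS-oxy)-4-(TES-oxy)-8-{2-[(TBS-oxy)methyl]acryloyloxy}-15-noreudesm-11(13)-en-12-oate | C=C(CO[Si](C)(C)C(C)(C)C)C(=O)O[C@H]1C[C@@]2(C)[C@H](O[Si](C)(C)C(C)(C)C)CC[C@H](O[Si](CC)(CC)CC)[C@@H]2[C@@H](O[Si](C)(C)C(C)(C)C)[C@@H]1C(=C)C(=O)OC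
A1 | alternative 1 | methyl (1β,5α,6α,7α-H,8α)-6-(TBS-oxy)-1-hydroxy-8-(4-methoxybenzyloxy)eudesma-4(15),11(13)-dien-12-oate | COc1ccc(CO[C@H]2C[C@@]3(C)[C@H](O)CCC(=C)[C@@H]3[C@@H](O[Si](C)(C)C(C)(C)C)[C@@H]2C(=C)C(=O)OC)cc1
A2 | alternative 1 | methyl (4E)-1β,10α-epoxy-6α-(TBS-oxy)-8α-(4-methoxybenzyloxy)germacra-4,11(13)-dien-12-oate | COc1ccc(CO[C@H]2C[C@@]3(C)O[C@@H]3CC/C(C)=C/[C@@H](O[Si](C)(C)C(C)(C)C)[C@@H]2C(=C)C(=O)OC)cc1
A3 | alternative 2 | (5α,7α-H)-1β,6α-bis(TBS-oxy)-4,4-(ethylenedioxy)-15-noreudesm-11-en-8α-ol | O[C@H]1C[C@@]2(C)[C@H](O[Si](C)(C)C(C)(C)C)CCC3(OCCO3)[C@@H]2[C@@H](O[Si](C)(C)C(C)(C)C)[C@@H]1C(C)=C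
A4 | alternative 2 | (5α)-1β,6α-bis(TBS-oxy)-4,4-(ethylenedioxy)-7,8-seco-15-noreudesm-7(11)-en-8-al | O=CC[C@@]1(C)[C@H](O[Si](C)(C)C(C)(C)C)CCC2(OCCO2)[C@@H]1[C@@H](O[Si](C)(C)C(C)(C)C)C=C(C)C
A5 | alternative 3 | methyl (5α,7α-H)-1β-(TBS-oxy)-4,4-(ethylenedioxy)-6α-hydroxy-8α-(4-methoxybenzyloxy)-15-noreudesm-11(13)-en-12-oate | COc1ccc(CO[C@H]2C[C@@]3(C)[C@H](O[Si](C)(C)C(C)(C)C)CCC4(OCCO4)[C@@H]3[C@@H](O)[C@@H]2C(=C)C(=O)OC)cc1
A6 | alternative 3 | methyl (5α,7Z)-1β-(TBS-oxy)-4,4-(ethylenedioxy)-8α-(4-methoxybenzyloxy)-6-oxo-13-(pinacolatoboryl)-6,7-seco-15-noreudesm-7(11)-en-12-oate | COc1ccc(CO[C@@H](C[C@@]2(C)[C@H](O[Si](C)(C)C(C)(C)C)CCC3(OCCO3)[C@@H]2C=O)/C=C(\C(=O)OC)CB2OC(C)(C)C(C)(C)O2)cc1
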